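**Retrosynthetic overview**
1. The last operations only unmask oxygen: three benzyl ethers (O4', O5'', O4''') and one MOM ether (O7''). Ring C of unit 2 (the 8''-linked apigenin) is traced back through a 2'-hydroxychalcone to an acetyl group, a free phenol (future O1'') and 4-(benzyloxy)benzaldehyde.
2. Structural feature used: C6 of ring A of unit 1 (the 7-methoxyflavone) is the only open carbon ortho to O5. C8'' of ring A of unit 2 is the only open carbon ortho to the oxygen that becomes O1''. Neither oxygen is alkylated in the target, so the two can carry a temporary O-Si(iPr)2-O bridge.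
3. Key disconnection: the C6-C8'' biaryl bond. It is made inside that bridge by palladium-catalysed C-H arylation of the unfunctionalised flavone C6-H with the aryl bromide of the unit 2 acetophenone, closing a seven-membered dioxasilepine.
4. The protecting groups follow from that step. The oxygen ortho to bromine carries MOM, because a benzyl ether there would cyclise onto its own phenyl ring to a 6H-benzo[c]chromene. The oxygen ortho to acetyl carries acid-stable benzyl, so that only the bridge phenol can later close ring C of unit 2.
5. Ring order: ring C of unit 1 (step 2), dioxasilepine (step 7, removed in step 8), ring C of unit 2 (step 10).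

Key step: step 7

Assumption: the SMILES gives no descriptor for the C6-C8'' axis, so the biaryl is made as the racemate.

Locants: unit 1 unprimed (ring B primed), unit 2 double-primed (ring B triple-primed). Before ring C of unit 2 exists, its ring A carries ethanone locants: C1 acetyl, C2 free OH, C3 = future C8'', C4 = future C7'', C6 = future C5''.

**Step 1**
Reactants: 1 1-(2,6-dihydroxy-4-methoxyphenyl)ethanone (2',6'-dihydroxy-4'-methoxyacetophenone); 2 4-(benzyloxy)benzoyl chloride
Product: 3 1-[4-(benzyloxy)phenyl]-3-(2,6-dihydroxy-4-methoxyphenyl)propane-1,3-dione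
Conditions: LiHMDS (4.2 equiv), THF, −78 → −10 °C; then 2 (1.0 equiv), −78 °C → rt; aq HCl work-up
Reagents that add atoms: none
Why: Claisen-type C-aroylation of a ketone enolate, the direct variant of the Baker-Venkataraman synthesis: excess LiHMDS converts 1 into its bis-phenoxide enolate, the enolate carbon is the most nucleophilic site, and the extra equivalent of base takes up the acidic proton of the 1,3-diketone as it forms.

**Step 2**
Reactants: 3 the 1,3-diketone
Product: 4 4'-benzyloxy-5-hydroxy-7-methoxyflavone
Conditions: H2SO4 (cat.), AcOH, 95 °C, short reaction time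
Reagents that add atoms: none
Why: Acid-catalysed cyclodehydration of an o-hydroxyaryl 1,3-diketone (closing stage of the Baker-Venkataraman flavone synthesis); the two ortho hydroxyls of 3 are equivalent, so a single flavone should form, the unused hydroxyl stays as the chelated 5-OH, and the aryl benzyl ether tolerates brief exposure to catalytic acid.

**Step 3**
Reactants: 5 1-(2,4,6-trihydroxyphenyl)ethanone (2',4',6'-trihydroxyacetophenone, dried)
Product: 6 1-[2,6-dihydroxy-4-(methoxymethoxy)phenyl]ethanone
Conditions: MOMCl (1.05 equiv), iPr2NEt (1.2 equiv), CH2Cl2, 0 °C → rt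
Reagents that add atoms: chloromethyl methyl ether (MOMCl), COCCl
Why: Williamson-type O-alkylation under stoichiometric control: the 4-OH is the only hydroxyl not hydrogen-bonded to the ketone and the most acidic one, so one equivalent of MOMCl should react there first.

**Step 4**
Reactants: 6 the 4-O-MOM ether
Product: 7 1-[6-(benzyloxy)-2-hydroxy-4-(methoxymethoxy)phenyl]ethanone
Conditions: BnBr (1.05 equiv), K2CO3 (1.2 equiv), acetone, reflux
Reagents that add atoms: benzyl bromide, BrCc1ccccc1
Why: Williamson ether synthesis: the two hydroxyls of 6 are equivalent, and once one is benzylated the other is held in a strong hydrogen bond to the ketone and reacts much more slowly, so the reaction can be stopped at the monoether.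

**Step 5**
Reactants: 7 the 6-O-benzyl 4-O-MOM acetophenone
Product: 8 1-[6-(benzyloxy)-3-bromo-2-hydroxy-4-(methoxymethoxy)phenyl]ethanone
Conditions: NBS (1.0 equiv), CH2Cl2, −10 → 0 °C, dark
Reagents that add atoms: N-bromosuccinimide, O=C1CCC(=O)N1Br
Why: Electrophilic aromatic bromination: the free phenol is the strongest donor and C3 (ortho to OH and OMOM, para to OBn) is less crowded than C5 between two alkoxy groups, which is the pattern established for 2-hydroxy-4,6-dialkoxyacetophenones, and the neutral by-product leaves the MOM acetal untouched.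

**Step 6**
Reactants: 8 the bromophenol; 9 dichlorodiisopropylsilane; 4 4'-benzyloxy-5-hydroxy-7-methoxyflavone
Product: 11 bis(aryloxy)diisopropylsilane joining O5 of flavone 4 to O2 of bromoacetophenone 8, via aryloxy(chloro)diisopropylsilane 10 (not isolated)
Conditions: 8, NaH (1.0 equiv), THF, 0 °C, added slowly to 9 (3 equiv), THF, 0 °C → rt; surplus 9 and solvent removed in vacuo; then the sodium salt of 4 (NaH, 1.0 equiv, THF-DMF, 0 °C), rt; quick filtration through Et3N-deactivated silica with exclusion of moisture
Reagents that add atoms: none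
Why: Two successive nucleophilic substitutions at silicon (mixed silyl ketal formation): the hindered sodium phenoxide of 8 meets an excess of 9 and stops at monochloride 10, and after removal of surplus 9 the preformed sodium 5-oxide of 4, whose hydrogen bond to C4=O is already broken, displaces the second chloride, amine bases being avoided so that the acetyl group next to silicon is not silylated through its enol.

**Step 7**
Reactants: 11 the silicon-bridged flavone and bromoacetophenone
Product: 12 dibenzo[d,f][1,3,2]dioxasilepine carrying the complete biaryl (flavone C6 bonded to acetophenone C3; ring atoms C5, O, Si(iPr)2, O, acetophenone C2, acetophenone C3, C6)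
Conditions: Pd(OAc)2 (10 mol %), PCy3·HBF4 (20 mol %), CsOPiv (2.5 equiv), 4 Å MS, mesitylene (0.02 M), 120 °C, Ar
Reagents that add atoms: none
Why: Zerovalent palladium, formed in situ from Pd(OAc)2 and PCy3, inserts into the C3-Br bond of the acetophenone ring, bromide is exchanged for pivalate, the pivalate removes the flavone C6 proton in a concerted metalation-deprotonation that gives an eight-membered diaryl palladacycle, and reductive elimination forms the bond that becomes the C6-C8'' axis. The closest known reaction type is the silicon-tethered palladium-catalysed intramolecular C-H arylation of bis(aryloxy)silanes that delivers unsymmetrical 2,2'-biphenols. The only ring closed is the seven-membered dioxasilepine, and it closes by aryl-aryl reductive elimination, that is, by formation of its single biaryl C-C bond. No stereocentre is created and the new axis forms as a racemate. Site selectivity for C6 over C8 is needed and is secured by the bridge, because from O5 only the two ortho carbons are within reach and C4a is quaternary; on the bromide side the MOM group on O4 offers no aryl C-H for a competing six-membered closure and the O6 benzyl group lies para to palladium, out of reach. CsOPiv as the sole base keeps the medium free of water and too weakly basic to enolise the acetyl group or strip the bridge.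

**Step 8**
Reactants: 12 the dioxasilepine
Product: 13 6-[3-acetyl-4-(benzyloxy)-2-hydroxy-6-(methoxymethoxy)phenyl]-4'-benzyloxy-5-hydroxy-7-methoxyflavone (the free 2,2'-biphenol)
Conditions: TBAF (2.2 equiv), AcOH (2.2 equiv), THF, 0 °C
Reagents that add atoms: none
Why: Fluoride-mediated cleavage of both Si-O(aryl) bonds, driven by the strength of the Si-F bond; AcOH protonates the two phenoxides at once, and MOM, benzyl ethers, ketone and flavone are inert to buffered fluoride.

**Step 9**
Reactants: 13 the biphenol; 14 4-(benzyloxy)benzaldehyde
Product: 15 (E)-2'-hydroxychalcone of unit 2, in which the acetyl group of 13 has become C(=O)-CH=CH-C6H4-4-OBn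
Conditions: 14 (1.5 equiv), KOH (50 % aq, 15 equiv), EtOH-THF, rt, Ar; cold 1 M HCl to pH 5
Reagents that add atoms: none
Why: Claisen-Schmidt condensation (crossed aldol, then E1cB loss of water) of the methyl ketone with a non-enolisable aldehyde, well established for 2-hydroxy-4,6-dialkoxyacetophenones; the E alkene is the thermodynamic product, and the flavone of unit 1 is shielded from hydroxide because it is present as its electron-rich 5-oxide.

**Step 10**
Reactants: 15 the chalcone
Product: 17 4',5'',4'''-tris(benzyloxy)-5,7''-dihydroxy-7-methoxy-6,8''-biflavone, via 7''-O-MOM biflavone 16 (not isolated)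
Conditions: I2 (10 mol %), DMSO, 120 °C; extractive work-up; crude material in 3 M HCl, MeOH-THF, 55 °C
Reagents that add atoms: none
Why: Iodine-DMSO oxidative cyclisation of a 2'-hydroxychalcone (oxa-Michael closure of ring C, iodination alpha to the ketone, loss of HI, reoxidation of HI by DMSO), in which only the former bridge phenol is free so that the biaryl carbon must end as C8''; the acid methanolysis that follows removes whatever MOM acetal survives and converges the material on 17.

**Step 11**
Reactants: 17 the tribenzyl biflavone
Product: 18 5,4',5'',7'',4'''-pentahydroxy-7-methoxy-6,8''-biflavone (CNP0246647.0, target)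
Conditions: H2 (1 atm), 10 % Pd/C, THF-MeOH, rt
Reagents that add atoms: none
Why: Catalytic hydrogenolysis of three aryl benzyl ethers; at one atmosphere and room temperature the flavone C2-C3 double bonds and the aryl methyl ether are normally left intact.

**Compound list**
1 | 1-(2,6-dihydroxy-4-methoxyphenyl)ethanone | CC(=O)c1c(O)cc(OC)cc1O | starting material
2 | 4-(benzyloxy)benzoyl chloride | O=C(Cl)c1ccc(OCc2ccccc2)cc1 | starting material
3 | 1-[4-(benzyloxy)phenyl]-3-(2,6-dihydroxy-4-methoxyphenyl)propane-1,3-dione | COc1cc(O)c(C(=O)CC(=O)c2ccc(OCc3ccccc3)cc2)c(O)c1 | intermediate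
4 | 4'-benzyloxy-5-hydroxy-7-methoxyflavone | COc1cc(O)c2c(=O)cc(-c3ccc(OCc4ccccc4)cc3)oc2c1 | intermediate
5 | 1-(2,4,6-trihydroxyphenyl)ethanone | CC(=O)c1c(O)cc(O)cc1O | starting material
6 | 1-[2,6-dihydroxy-4-(methoxymethoxy)phenyl]ethanone | CC(=O)c1c(O)cc(OCOC)cc1O | intermediate
7 | 1-[6-(benzyloxy)-2-hydroxy-4-(methoxymethoxy)phenyl]ethanone | CC(=O)c1c(O)cc(OCOC)cc1OCc1ccccc1 | intermediate
8 | 1-[6-(benzyloxy)-3-bromo-2-hydroxy-4-(methoxymethoxy)phenyl]ethanone | CC(=O)c1c(O)c(Br)c(OCOC)cc1OCc1ccccc1 | intermediate
9 | dichlorodiisopropylsilane | CC(C)[Si](Cl)(Cl)C(C)C | starting material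
10 | [2-acetyl-3-(benzyloxy)-6-bromo-5-(methoxymethoxy)phenoxy]chlorodiisopropylsilane | CC(=O)c1c(O[Si](Cl)(C(C)C)C(C)C)c(Br)c(OCOC)cc1OCc1ccccc1 | intermediate
11 | diisopropylsilylene-bridged flavone and bromoacetophenone | COc1cc2oc(-c3ccc(OCc4ccccc4)cc3)cc(=O)c2c(O[Si](C(C)C)(C(C)C)Oc2c(Br)c(OCOC)cc(OCc3ccccc3)c2C(C)=O)c1 | intermediate
12 | dibenzo-dioxasilepine with the complete biaryl | COc1cc2oc(-c3ccc(OCc4ccccc4)cc3)cc(=O)c2c5O[Si](C(C)C)(C(C)C)Oc6c(C(C)=O)c(OCc7ccccc7)cc(OCOC)c6-c15 | intermediate
13 | 6-[3-acetyl-4-(benzyloxy)-2-hydroxy-6-(methoxymethoxy)phenyl]-4'-benzyloxy-5-hydroxy-7-methoxyflavone | COc1cc2oc(-c3ccc(OCc4ccccc4)cc3)cc(=O)c2c(O)c1-c1c(O)c(C(C)=O)c(OCc2ccccc2)cc1OCOC | intermediate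
14 | 4-(benzyloxy)benzaldehyde | O=Cc1ccc(OCc2ccccc2)cc1 | starting material
15 | (E)-chalcone of unit 2 | COc1cc2oc(-c3ccc(OCc4ccccc4)cc3)cc(=O)c2c(O)c1-c1c(O)c(C(=O)/C=C/c2ccc(OCc3ccccc3)cc2)c(OCc2ccccc2)cc1OCOC | intermediate
16 | 4',5'',4'''-tris(benzyloxy)-5-hydroxy-7-methoxy-7''-(methoxymethoxy)-6,8''-biflavone | COc1cc2oc(-c3ccc(OCc4ccccc4)cc3)cc(=O)c2c(O)c1-c1c(OCOC)cc(OCc2ccccc2)c2c(=O)cc(-c3ccc(OCc4ccccc4)cc3)oc12 | intermediate
17 | 4',5'',4'''-tris(benzyloxy)-5,7''-dihydroxy-7-methoxy-6,8''-biflavone | COc1cc2oc(-c3ccc(OCc4ccccc4)cc3)cc(=O)c2c(O)c1-c1c(O)cc(OCc2ccccc2)c2c(=O)cc(-c3ccc(OCc4ccccc4)cc3)oc12 | intermediate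
18 | 5,4',5'',7'',4'''-pentahydroxy-7-methoxy-6,8''-biflavone | COc1cc2oc(-c3ccc(O)cc3)cc(=O)c2c(O)c1-c1c(O)cc(O)c2c(=O)cc(-c3ccc(O)cc3)oc12 | target

**Total step count:** 11
**Longest linear sequence:** 9 steps (5 → 18, steps 3 to 11)

**Steps most likely to fail**

**Step 7.**
- What may go wrong: oxidative addition into the electron-rich, doubly ortho-oxygenated C-Br bond may be slow. The aryl palladium species may be protonated, giving simple loss of bromine. The metalation-deprotonation may stall because four ortho oxygens crowd the forming axis. The bridge may be lost through attack of pivalate or of the acetyl enolate at silicon before the coupling occurs.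
- Fallback: both carbons are functionalised and the same bond is made by an intermolecular Suzuki-Miyaura coupling. It sets out from 4 and 8 and comes back at 13, so steps 6 to 8 are bypassed. Flavone 4 is iodinated ortho to its chelated hydroxyl with BnMe3NICl2 and CaCO3 in CH2Cl2-MeOH to give 4'-benzyloxy-5-hydroxy-6-iodo-7-methoxyflavone F1. Bromide 8 undergoes Miyaura borylation (B2pin2, Pd2(dba)3, XPhos, KOAc, dioxane, 100 °C) to give 1-[6-(benzyloxy)-2-hydroxy-4-(methoxymethoxy)-3-(4,4,5,5-tetramethyl-1,3,2-dioxaborolan-2-yl)phenyl]ethanone F2. The two are then coupled with Pd(OAc)2, SPhos and K3PO4 in toluene-water at 90 °C, which should give 13 directly.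

**Step 6.**
- What may go wrong: aryloxy groups may redistribute at silicon to give the two symmetrical silanes. The chelation-prone 5-oxide may attack the hindered chlorosilane only sluggishly. The chlorosilane may close onto the enol of its own acetyl group. The mixed silyl ketal may hydrolyse during isolation.
- Fallback: silicon is introduced as a monofunctional hydrosilane and activated only afterwards. It sets out from 8 and comes back at 11. Phenol 8 is silylated with chlorodiisopropylsilane and imidazole in CH2Cl2 to give the isolable [2-acetyl-3-(benzyloxy)-6-bromo-5-(methoxymethoxy)phenoxy]diisopropylsilane F3, which can be purified and weighed exactly. Its Si-H bond is then brominated with NBS in CH2Cl2 at 0 °C; the ring is deactivated by acetyl and bromine and no longer carries a free phenol. This gives the more electrophilic [2-acetyl-3-(benzyloxy)-6-bromo-5-(methoxymethoxy)phenoxy]bromodiisopropylsilane F4. F4 is treated at once with the sodium salt of 4 in THF to give 11.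

**Step 9.**
- What may go wrong: hydroxide may add to C2 of the unit 1 pyranone during the long exposure to aqueous KOH and open the ring. Reclosure through the other ortho oxygen (Wessely-Moser type isomerisation) would move the axis from C6 to C8. The crowded ketone may also condense only slowly.
- Fallback: ring C of unit 2 is built by the acylation route already used for unit 1, without aqueous base. It sets out from 13 and comes back at 17, bypassing 15 and 16. Compound 13 is converted with LiHMDS (4.2 equiv, THF, −78 °C) into its bis-phenoxide enolate and C-aroylated with acid chloride 2. This gives the 1,3-diketone 6-{4-(benzyloxy)-3-[3-(4-benzyloxyphenyl)-3-oxopropanoyl]-2-hydroxy-6-(methoxymethoxy)phenyl}-4'-benzyloxy-5-hydroxy-7-methoxyflavone F5. Warming F5 in 3 M HCl, MeOH-THF brings about cyclodehydration through the only free ortho phenol and removes the MOM group in the same operation, giving 17.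

**Further compounds**
F1 | step 7 | 4'-benzyloxy-5-hydroxy-6-iodo-7-methoxyflavone | COc1cc2oc(-c3ccc(OCc4ccccc4)cc3)cc(=O)c2c(O)c1I
F2 | step 7 | 1-[6-(benzyloxy)-2-hydroxy-4-(methoxymethoxy)-3-(4,4,5,5-tetramethyl-1,3,2-dioxaborolan-2-yl)phenyl]ethanone | CC(=O)c1c(O)c(B2OC(C)(C)C(C)(C)O2)c(OCOC)cc1OCc1ccccc1
F3 | step 6 | [2-acetyl-3-(benzyloxy)-6-bromo-5-(methoxymethoxy)phenoxy]diisopropylsilane | CC(=O)c1c(O[SiH](C(C)C)C(C)C)c(Br)c(OCOC)cc1OCc1ccccc1
F4 | step 6 | [2-acetyl-3-(benzyloxy)-6-bromo-5-(methoxymethoxy)phenoxy]bromodiisopropylsilane | CC(=O)c1c(O[Si](Br)(C(C)C)C(C)C)c(Br)c(OCOC)cc1OCc1ccccc1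
F5 | step 9 | 6-{4-(benzyloxy)-3-[3-(4-benzyloxyphenyl)-3-oxopropanoyl]-2-hydroxy-6-(methoxymethoxy)phenyl}-4'-benzyloxy-5-hydroxy-7-methoxyflavone | COc1cc2oc(-c3ccc(OCc4ccccc4)cc3)cc(=O)c2c(O)c1-c1c(O)c(C(=O)CC(=O)c2ccc(OCc3ccccc3)cc2)c(OCc2ccccc2)cc1OCOC
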